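## Retrosynthetic overview

- The triene is cut at the bond between the ring vinyl group and the dienamide (Heck), giving a 4-vinyl epoxyquinol and the bromodienamide of 2-aminocyclopentane-1,3-dione.
- The ring N–acyl bond is cut into a ring vinyl isocyanate (Curtius rearrangement of the shikimate carboxyl group) and (2E,4R)-2,4-dimethyloct-2-enoic acid.
- The C4 carbinol and the C1 ketone come from one [4+2] cycloaddition of singlet oxygen to a cyclohexa-1,3-diene, anti to a cis-acetonide, followed by Kornblum–DeLaMare opening of the endoperoxide.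
- The diene comes from (−)-shikimic acid (C5 ketone, dienyl triflate, Stille vinylation); its cis-3,4-diol becomes the epoxide with net retention.
- Ring order: the carbocycle is bought (shikimic acid); acetonide ring (step 9); endoperoxide ring by cycloaddition (step 15, opened in the same flask); oxirane (step 17). The cyclopentenone ring is bought as cyclopentane-1,3-dione.

Assumption: the target is taken exactly as the SMILES reads; with cyclohexenone numbering (C1 = C=O, C2 = C–N, C4 = C–OH) it is (4R,5R,6S), with the C4–OH anti to the epoxide oxygen, and the enamide chain is (2E,4R).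

## Route

**Step 1**
Reactants: 1 (S)-3-bromo-2-methylpropan-1-ol
Product: 2 (R)-2-methylhexan-1-ol
Conditions: n-PrMgBr (2.5 equiv), Li2CuCl4 (3 mol %), THF, −78 °C to rt
Reagents that add atoms: n-propylmagnesium bromide, CCC[Mg]Br
Why: Kochi copper-catalysed sp3–sp3 Grignard coupling at the primary bromide (the first equivalent masks the OH as its alkoxide); the bought stereocenter is not at the reacting carbon and only its descriptor changes (S to R) through CIP priorities.

**Step 2**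
Reactants: 2 (R)-2-methylhexan-1-ol
Product: 4 ethyl (2E,4R)-2,4-dimethyloct-2-enoate, via (R)-2-methylhexanal 3 (not isolated)
Conditions: TEMPO (10 mol %), PhI(OAc)2, CH2Cl2, rt; then Ph3P=C(Me)CO2Et, rt
Reagents that add atoms: ethyl 2-(triphenylphosphoranylidene)propanoate, CCOC(=O)C(C)=P(c1ccccc1)(c1ccccc1)c1ccccc1
Why: Oxoammonium (TEMPO) oxidation followed in the same flask by Wittig olefination with a stabilised ylide gives the (E)-enoate and traps the α-chiral aldehyde before it can epimerise.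

**Step 3**
Reactants: 4 ethyl (2E,4R)-2,4-dimethyloct-2-enoate
Product: 5 (2E,4R)-2,4-dimethyloct-2-enoic acid
Conditions: LiOH, THF/MeOH/H2O, rt; then 1 M HCl
Reagents that add atoms: lithium hydroxide, [Li+].[OH-]
Why: Saponification of the ester; the γ-stereocenter and the (E)-alkene are not affected.

**Step 4**
Reactants: 6 cyclopentane-1,3-dione
Product: 7 2-(hydroxyimino)cyclopentane-1,3-dione
Conditions: NaNO2, aq. HCl, 0 °C
Reagents that add atoms: sodium nitrite, [Na+].[O-]N=O
Why: Electrophilic nitrosation of the enol at C2, the nitroso compound tautomerising to the oxime.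

**Step 5**
Reactants: 7 2-(hydroxyimino)cyclopentane-1,3-dione
Product: 8 2-amino-3-hydroxycyclopent-2-en-1-one hydrochloride
Conditions: H2 (1 atm), palladium on carbon (10% Pd/C), HCl, MeOH, rt
Reagents that add atoms: hydrogen chloride, Cl
Why: Catalytic hydrogenation of the oxime (C=N reduction and N–O hydrogenolysis), the amine being held as its salt to prevent self-condensation.

**Step 6**
Reactants: 9 glutaconaldehyde potassium salt
Product: 10 (2E,4E)-5-bromopenta-2,4-dienal
Conditions: Ph3PBr2, CH2Cl2, 0 °C to rt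
Reagents that add atoms: triphenylphosphine dibromide, BrP(Br)(c1ccccc1)(c1ccccc1)c1ccccc1
Why: The enolate oxygen is activated as an oxyphosphonium and replaced by bromide in a vinylogous addition–elimination, giving the all-(E) bromodienal.

**Step 7**
Reactants: 10 (2E,4E)-5-bromopenta-2,4-dienal
Product: 11 (2E,4E)-5-bromopenta-2,4-dienoic acid
Conditions: NaClO2, NaH2PO4, 2-methylbut-2-ene, t-BuOH/H2O, 0 °C to rt
Reagents that add atoms: sodium chlorite, [Na+].[O-]Cl=O
Why: Pinnick oxidation converts the enal to the acid without touching the bromodiene.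

**Step 8**
Reactants: 11 (2E,4E)-5-bromopenta-2,4-dienoic acid; 8 2-amino-3-hydroxycyclopent-2-en-1-one hydrochloride
Product: 12 (2E,4E)-5-bromo-N-(2-hydroxy-5-oxocyclopent-1-en-1-yl)penta-2,4-dienamide
Conditions: EDC·HCl, HOBt, N-methylmorpholine, DMF, 0 °C to rt
Reagents that add atoms: none
Why: Carbodiimide/HOBt amide coupling; any O-acyl enol ester transfers its acyl group to nitrogen.

**Step 9**
Reactants: 13 (−)-shikimic acid
Product: 15 methyl (3R,4S,5R)-5-hydroxy-3,4-(isopropylidenedioxy)cyclohex-1-ene-1-carboxylate, via methyl shikimate 14 (not isolated)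
Conditions: MeOH, CSA (cat.), reflux; evaporate; Me2C(OMe)2, acetone, rt
Reagents that add atoms: methanol, CO; 2,2-dimethoxypropane, COC(C)(C)OC
Why: Fischer esterification, then acetonide formation on the only cis-diol (C3/C4), leaving the C5–OH free; all three bought stereocenters are kept.

**Step 10**
Reactants: 15 methyl (3R,4S,5R)-5-hydroxy-3,4-(isopropylidenedioxy)cyclohex-1-ene-1-carboxylate
Product: 16 methyl (3R,4R)-3,4-(isopropylidenedioxy)-5-oxocyclohex-1-ene-1-carboxylate
Conditions: Dess–Martin periodinane, CH2Cl2, 0 °C to rt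
Reagents that add atoms: none
Why: Dess–Martin oxidation of the secondary alcohol under non-basic conditions, which avoids β-elimination and aromatisation of the ketone (used crude).

**Step 11**
Reactants: 16 methyl (3R,4R)-3,4-(isopropylidenedioxy)-5-oxocyclohex-1-ene-1-carboxylate
Product: 17 methyl (3R,4R)-3,4-(isopropylidenedioxy)-5-(trifluoromethylsulfonyloxy)cyclohexa-1,5-diene-1-carboxylate
Conditions: KN(SiMe3)2, THF, −78 °C; Comins' reagent, −78 °C
Reagents that add atoms: Comins' reagent [N-(5-chloropyridin-2-yl)bis(trifluoromethanesulfonimide)], FC(F)(F)S(=O)(=O)N(c1ccc(Cl)cn1)S(=O)(=O)C(F)(F)F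
Why: The C6 methylene is both α to the ketone and allylic, so the conjugated dienolate forms there and is O-triflated (enol triflate formation) at −78 °C, before it can expel the C3 oxygen.

**Step 12**
Reactants: 17 methyl (3R,4R)-3,4-(isopropylidenedioxy)-5-(trifluoromethylsulfonyloxy)cyclohexa-1,5-diene-1-carboxylate
Product: 18 methyl (3R,4S)-5-ethenyl-3,4-(isopropylidenedioxy)cyclohexa-1,5-diene-1-carboxylate
Conditions: CH2=CHSnBu3, Pd(PPh3)4 (5 mol %), LiCl, THF, 60 °C
Reagents that add atoms: tributyl(ethenyl)stannane, C=C[Sn](CCCC)(CCCC)CCCC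
Why: Stille coupling of the dienyl triflate (LiCl-promoted) installs the vinyl group that becomes the first two carbons of the triene; no stereocenter is involved.

**Step 13**
Reactants: 18 methyl (3R,4S)-5-ethenyl-3,4-(isopropylidenedioxy)cyclohexa-1,5-diene-1-carboxylate
Product: 19 (3R,4S)-5-ethenyl-3,4-(isopropylidenedioxy)cyclohexa-1,5-diene-1-carboxylic acid
Conditions: LiOH, THF/H2O, 0 °C to rt; then 1 M HCl to pH 4, 0 °C
Reagents that add atoms: lithium hydroxide, [Li+].[OH-]
Why: Saponification of the dienoate; acidification is kept mild and cold because the diene acetonide is acid-labile.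

**Step 14**
Reactants: 19 (3R,4S)-5-ethenyl-3,4-(isopropylidenedioxy)cyclohexa-1,5-diene-1-carboxylic acid; 5 (2E,4R)-2,4-dimethyloct-2-enoic acid
Product: 22 (2E,4R)-N-[(3R,4S)-5-ethenyl-3,4-(isopropylidenedioxy)cyclohexa-1,5-dien-1-yl]-2,4-dimethyloct-2-enamide, via acyl azide 20 (not isolated), via vinyl isocyanate 21 (not isolated)
Conditions: (PhO)2P(O)N3 (1.0 equiv), Et3N, toluene, 0 °C to rt; 80 °C; then 5, DMAP (20 mol %), 60 °C
Reagents that add atoms: diphenylphosphoryl azide, [N-]=[N+]=NP(=O)(Oc1ccccc1)Oc1ccccc1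
Why: Curtius rearrangement turns the ring carboxyl into a vinyl isocyanate, and DMAP-catalysed addition of acid 5 gives a mixed carbamic anhydride that loses CO2 to the enamide; no stereocenter is touched.

**Step 15**
Reactants: 22 (2E,4R)-N-[(3R,4S)-5-ethenyl-3,4-(isopropylidenedioxy)cyclohexa-1,5-dien-1-yl]-2,4-dimethyloct-2-enamide
Product: 24 (4R,5R,6S)-2-[(2E,4R)-2,4-dimethyloct-2-enoylamino]-4-ethenyl-4-hydroxy-5,6-(isopropylidenedioxy)cyclohex-2-en-1-one, via endoperoxide 23 (not isolated)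
Conditions: O2, tetraphenylporphyrin (1 mol %), visible light, CH2Cl2, −78 °C; then Et3N, −78 to 0 °C
Reagents that add atoms: dioxygen, O=O
Why: [4+2] cycloaddition of singlet oxygen to the s-cis ring diene on the face opposite the cis-acetonide builds the 2,3-dioxabicyclo[2.2.2]octene ring and sets C4 (oxygen anti to the C5/C6 oxygens); Kornblum–DeLaMare opening, with Et3N removing the only bridgehead hydrogen, gives the C1 ketone and the tertiary C4–OH.

**Step 16**
Reactants: 24 (4R,5R,6S)-2-[(2E,4R)-2,4-dimethyloct-2-enoylamino]-4-ethenyl-4-hydroxy-5,6-(isopropylidenedioxy)cyclohex-2-en-1-one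
Product: 25 (4R,5R,6S)-2-[(2E,4R)-2,4-dimethyloct-2-enoylamino]-4-ethenyl-4,5,6-trihydroxycyclohex-2-en-1-one
Conditions: AcOH/H2O (4:1), 45 °C
Reagents that add atoms: none
Why: Mild acid hydrolysis of the acetonide; the tertiary alcohol next to the electron-poor enone does not ionise under these conditions.

**Step 17**
Reactants: 25 (4R,5R,6S)-2-[(2E,4R)-2,4-dimethyloct-2-enoylamino]-4-ethenyl-4,5,6-trihydroxycyclohex-2-en-1-one
Product: 28 (4R,5R,6S)-2-[(2E,4R)-2,4-dimethyloct-2-enoylamino]-4-ethenyl-5,6-epoxy-4-hydroxycyclohex-2-en-1-one, via cyclic orthoacetate 26 (not isolated), via bromo acetate 27 (not isolated)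
Conditions: MeC(OMe)3, PPTS (cat.), CH2Cl2, rt; evaporate; AcBr, CH2Cl2, 0 °C; evaporate; K2CO3, MeOH, 0 °C
Reagents that add atoms: none
Why: Kolb–Sharpless diol-to-epoxide sequence: bromide opens the acetoxonium ion with inversion (at C6, α to the ketone) and the C5 alkoxide then displaces bromide with a second inversion, so the oxirane keeps the face of the bought cis-diol, anti to the C4–OH.

**Step 18**
Reactants: 28 (4R,5R,6S)-2-[(2E,4R)-2,4-dimethyloct-2-enoylamino]-4-ethenyl-5,6-epoxy-4-hydroxycyclohex-2-en-1-one; 12 (2E,4E)-5-bromo-N-(2-hydroxy-5-oxocyclopent-1-en-1-yl)penta-2,4-dienamide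
Product: 29 (4R,5R,6S)-2-[(2E,4R)-2,4-dimethyloct-2-enoylamino]-5,6-epoxy-4-hydroxy-4-[(1E,3E,5E)-7-[(2-hydroxy-5-oxocyclopent-1-en-1-yl)amino]-7-oxohepta-1,3,5-trien-1-yl]cyclohex-2-en-1-one (target)
Conditions: Pd(OAc)2 (10 mol %), Bu4NCl, NaHCO3, DMF, 45 °C, argon, dark
Reagents that add atoms: none
Why: Jeffery-type Heck reaction: the alkenylpalladium from 12 adds to the terminal CH2 of the vinyl group and syn β-hydride elimination can only give the (E)-alkene because the tertiary carbinol has no β-hydrogen; the bromide geometry is retained, giving the (E,E,E)-triene.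

## Compound list

1 | (S)-3-bromo-2-methylpropan-1-ol | OC[C@H](C)CBr | starting material
2 | (R)-2-methylhexan-1-ol | OC[C@H](C)CCCC | intermediate
3 | (R)-2-methylhexanal | O=C[C@H](C)CCCC | intermediate
4 | ethyl (2E,4R)-2,4-dimethyloct-2-enoate | CCCC[C@@H](C)/C=C(\C)C(=O)OCC | intermediate
5 | (2E,4R)-2,4-dimethyloct-2-enoic acid | CCCC[C@@H](C)/C=C(\C)C(=O)O | intermediate
6 | cyclopentane-1,3-dione | O=C1CCC(=O)C1 | starting material
7 | 2-(hydroxyimino)cyclopentane-1,3-dione | ON=C1C(=O)CCC1=O | intermediate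
8 | 2-amino-3-hydroxycyclopent-2-en-1-one hydrochloride | NC1=C(O)CCC1=O.Cl | intermediate
9 | glutaconaldehyde potassium salt, potassium (1E,3E)-5-oxopenta-1,3-dien-1-olate | [K+].[O-]/C=C/C=C/C=O | starting material
10 | (2E,4E)-5-bromopenta-2,4-dienal | O=C/C=C/C=C/Br | intermediate
11 | (2E,4E)-5-bromopenta-2,4-dienoic acid | OC(=O)/C=C/C=C/Br | intermediate
12 | (2E,4E)-5-bromo-N-(2-hydroxy-5-oxocyclopent-1-en-1-yl)penta-2,4-dienamide | O=C(/C=C/C=C/Br)NC1=C(O)CCC1=O | intermediate
13 | (−)-shikimic acid, (3R,4S,5R)-3,4,5-trihydroxycyclohex-1-ene-1-carboxylic acid | OC(=O)C1=C[C@@H](O)[C@@H](O)[C@H](O)C1 | starting material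
14 | methyl shikimate, methyl (3R,4S,5R)-3,4,5-trihydroxycyclohex-1-ene-1-carboxylate | COC(=O)C1=C[C@@H](O)[C@@H](O)[C@H](O)C1 | intermediate
15 | methyl (3R,4S,5R)-5-hydroxy-3,4-(isopropylidenedioxy)cyclohex-1-ene-1-carboxylate | COC(=O)C1=C[C@H]2OC(C)(C)O[C@H]2[C@H](O)C1 | intermediate
16 | methyl (3R,4R)-3,4-(isopropylidenedioxy)-5-oxocyclohex-1-ene-1-carboxylate | COC(=O)C1=C[C@H]2OC(C)(C)O[C@H]2C(=O)C1 | intermediate
17 | methyl (3R,4R)-3,4-(isopropylidenedioxy)-5-(trifluoromethylsulfonyloxy)cyclohexa-1,5-diene-1-carboxylate | COC(=O)C1=C[C@H]2OC(C)(C)O[C@H]2C(OS(=O)(=O)C(F)(F)F)=C1 | intermediate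
18 | methyl (3R,4S)-5-ethenyl-3,4-(isopropylidenedioxy)cyclohexa-1,5-diene-1-carboxylate | COC(=O)C1=C[C@H]2OC(C)(C)O[C@H]2C(C=C)=C1 | intermediate
19 | (3R,4S)-5-ethenyl-3,4-(isopropylidenedioxy)cyclohexa-1,5-diene-1-carboxylic acid | OC(=O)C1=C[C@H]2OC(C)(C)O[C@H]2C(C=C)=C1 | intermediate
20 | (3R,4S)-5-ethenyl-3,4-(isopropylidenedioxy)cyclohexa-1,5-diene-1-carbonyl azide | [N-]=[N+]=NC(=O)C1=C[C@H]2OC(C)(C)O[C@H]2C(C=C)=C1 | intermediate
21 | (3R,4S)-5-ethenyl-1-isocyanato-3,4-(isopropylidenedioxy)cyclohexa-1,5-diene | O=C=NC1=C[C@H]2OC(C)(C)O[C@H]2C(C=C)=C1 | intermediate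
22 | (2E,4R)-N-[(3R,4S)-5-ethenyl-3,4-(isopropylidenedioxy)cyclohexa-1,5-dien-1-yl]-2,4-dimethyloct-2-enamide | CCCC[C@@H](C)/C=C(\C)C(=O)NC1=C[C@H]2OC(C)(C)O[C@H]2C(C=C)=C1 | intermediate
23 | endoperoxide of 22 (2,3-dioxabicyclo[2.2.2]oct-5-ene; O–O bridge from old C2 to old C5 on the face opposite the acetonide) | CCCC[C@@H](C)/C=C(\C)C(=O)NC1=C[C@@]4(C=C)OO[C@@H]1[C@H]2OC(C)(C)O[C@H]24 | intermediate
24 | (4R,5R,6S)-2-[(2E,4R)-2,4-dimethyloct-2-enoylamino]-4-ethenyl-4-hydroxy-5,6-(isopropylidenedioxy)cyclohex-2-en-1-one | CCCC[C@@H](C)/C=C(\C)C(=O)NC1=C[C@](O)(C=C)[C@@H]2OC(C)(C)O[C@@H]2C1=O | intermediate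
25 | (4R,5R,6S)-2-[(2E,4R)-2,4-dimethyloct-2-enoylamino]-4-ethenyl-4,5,6-trihydroxycyclohex-2-en-1-one | CCCC[C@@H](C)/C=C(\C)C(=O)NC1=C[C@](O)(C=C)[C@H](O)[C@H](O)C1=O | intermediate
26 | cyclic 5,6-O-(1-methoxyethylidene) orthoacetate of 25 (mixture at the orthoester carbon) | CCCC[C@@H](C)/C=C(\C)C(=O)NC1=C[C@](O)(C=C)[C@@H]2OC(C)(OC)O[C@@H]2C1=O | intermediate
27 | (4R,5S,6R)-5-acetoxy-6-bromo-2-[(2E,4R)-2,4-dimethyloct-2-enoylamino]-4-ethenyl-4-hydroxycyclohex-2-en-1-one | CCCC[C@@H](C)/C=C(\C)C(=O)NC1=C[C@](O)(C=C)[C@H](OC(C)=O)[C@@H](Br)C1=O | intermediate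
28 | (4R,5R,6S)-2-[(2E,4R)-2,4-dimethyloct-2-enoylamino]-4-ethenyl-5,6-epoxy-4-hydroxycyclohex-2-en-1-one | CCCC[C@@H](C)/C=C(\C)C(=O)NC1=C[C@](O)(C=C)[C@@H]2O[C@@H]2C1=O | intermediate
29 | (4R,5R,6S)-2-[(2E,4R)-2,4-dimethyloct-2-enoylamino]-5,6-epoxy-4-hydroxy-4-[(1E,3E,5E)-7-[(2-hydroxy-5-oxocyclopent-1-en-1-yl)amino]-7-oxohepta-1,3,5-trien-1-yl]cyclohex-2-en-1-one (CNP0259711.3) | CCCC[C@@H](C)/C=C(\C)C(=O)NC1=C[C@](O)(/C=C/C=C/C=C/C(=O)NC2=C(O)CCC2=O)[C@@H]2O[C@@H]2C1=O | target

## Step count and risks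

Total step count: 18 (steps 1–3 upper acid, steps 4–8 bromodienamide, steps 9–18 core and assembly).
Longest linear sequence: 10 steps (13 to 29, steps 9–18).

The three steps most likely to fail:

**Step 14 (Curtius rearrangement and isocyanate–acid condensation).** The vinyl isocyanate may give urea or anhydride instead of the enamide, and the triene can dimerise at 80 °C. The fallback sets out from 19 and rejoins the route at 24. The same Curtius rearrangement is run, but isocyanate 21 is trapped with 2-(trimethylsilyl)ethanol to give 2-(trimethylsilyl)ethyl N-[(3R,4S)-5-ethenyl-3,4-(isopropylidenedioxy)cyclohexa-1,5-dien-1-yl]carbamate F1. The singlet-oxygen cycloaddition and Et3N opening are then done on this less electron-rich carbamate to give 2-(trimethylsilyl)ethyl N-[(4R,5R,6S)-4-ethenyl-4-hydroxy-5,6-(isopropylidenedioxy)-1-oxocyclohex-2-en-2-yl]carbamate F2. Bu4NF in THF at 0 °C removes the carbamate to give (4R,5R,6S)-2-amino-4-ethenyl-4-hydroxy-5,6-(isopropylidenedioxy)cyclohex-2-en-1-one F3. This aminoenone is acylated in pyridine/CH2Cl2 with (2E,4R)-2,4-dimethyloct-2-enoyl chloride F4 (made from 5 with oxalyl chloride and catalytic DMF), which gives 24.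

**Step 17 (cis-diol to epoxide next to the ketone).** The bromo acetate 27 can lose acetate by E1cB elimination under carbonate, and AcBr may attack the tertiary allylic alcohol. The fallback sets out from 25 and rejoins the route at 28; it avoids any acyloxy leaving group β to the ketone. 1,1'-Thionyldiimidazole in THF at −20 °C closes the cis-diol to the cyclic sulfite of 25 (5,6-O-sulfinyl derivative) F5. LiBr in acetone at 40 °C opens it at C6, the carbon activated by the ketone, with inversion; aqueous work-up releases (4R,5S,6R)-6-bromo-2-[(2E,4R)-2,4-dimethyloct-2-enoylamino]-4-ethenyl-4,5-dihydroxycyclohex-2-en-1-one F6. K2CO3 in MeOH at 0 °C closes the free bromohydrin to 28.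

**Step 18 (late Heck coupling).** The base- and heat-sensitive epoxyquinol and the acidic enol of 12 may not tolerate the Heck conditions, or insertion may be sluggish. The fallback sets out from 28 and rejoins the route at 29. Cross-metathesis of 28 with vinylboronic acid pinacol ester (second-generation Grubbs catalyst, RuCl2(H2IMes)(PCy3)(=CHPh), CH2Cl2, 40 °C) gives (4R,5R,6S)-2-[(2E,4R)-2,4-dimethyloct-2-enoylamino]-5,6-epoxy-4-hydroxy-4-[(E)-2-(4,4,5,5-tetramethyl-1,3,2-dioxaborolan-2-yl)ethenyl]cyclohex-2-en-1-one F7. Suzuki–Miyaura coupling of this boronate with 12 (Pd(PPh3)4, aqueous K3PO4, THF, rt) gives 29.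

## Further compounds

F1 | step 14 | 2-(trimethylsilyl)ethyl N-[(3R,4S)-5-ethenyl-3,4-(isopropylidenedioxy)cyclohexa-1,5-dien-1-yl]carbamate | C[Si](C)(C)CCOC(=O)NC1=C[C@H]2OC(C)(C)O[C@H]2C(C=C)=C1
F2 | step 14 | 2-(trimethylsilyl)ethyl N-[(4R,5R,6S)-4-ethenyl-4-hydroxy-5,6-(isopropylidenedioxy)-1-oxocyclohex-2-en-2-yl]carbamate | C[Si](C)(C)CCOC(=O)NC1=C[C@](O)(C=C)[C@@H]2OC(C)(C)O[C@@H]2C1=O
F3 | step 14 | (4R,5R,6S)-2-amino-4-ethenyl-4-hydroxy-5,6-(isopropylidenedioxy)cyclohex-2-en-1-one | NC1=C[C@](O)(C=C)[C@@H]2OC(C)(C)O[C@@H]2C1=O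
F4 | step 14 | (2E,4R)-2,4-dimethyloct-2-enoyl chloride | CCCC[C@@H](C)/C=C(\C)C(Cl)=O
F5 | step 17 | cyclic sulfite of 25 (5,6-O-sulfinyl; mixture at sulfur) | CCCC[C@@H](C)/C=C(\C)C(=O)NC1=C[C@](O)(C=C)[C@@H]2OS(=O)O[C@@H]2C1=O
F6 | step 17 | (4R,5S,6R)-6-bromo-2-[(2E,4R)-2,4-dimethyloct-2-enoylamino]-4-ethenyl-4,5-dihydroxycyclohex-2-en-1-one | CCCC[C@@H](C)/C=C(\C)C(=O)NC1=C[C@](O)(C=C)[C@H](O)[C@@H](Br)C1=O
F7 | step 18 | (4R,5R,6S)-2-[(2E,4R)-2,4-dimethyloct-2-enoylamino]-5,6-epoxy-4-hydroxy-4-[(E)-2-(4,4,5,5-tetramethyl-1,3,2-dioxaborolan-2-yl)ethenyl]cyclohex-2-en-1-one | CCCC[C@@H](C)/C=C(\C)C(=O)NC1=C[C@](O)(/C=C/B3OC(C)(C)C(C)(C)O3)[C@@H]2O[C@@H]2C1=O
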